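**Retrosynthetic overview**

1. Target 19 ⇒ macrocyclic C6 alcohol 16 + (S)-2-methylglycidic acid 18 (ester bond, last step).
2. 16 ⇒ diene 15 (C4=C5 by ring-closing metathesis, ten-membered carbocycle closed last) ⇒ bromomethyl butenolide 13 + acrolein (C6–C7 by indium Barbier, gives the α-methylene lactone) ⇒ ester 12 (butenolide by RCM) ⇒ furanone alcohol 10.
3. The furanone ring (O, C10, C1, C2, C3) ⇒ ring expansion of the oxirane (O, C10, C1) of epoxy ketal 8. The enabling feature is that C1 is also bonded to O8 of a temporary tetrahydrofuran (so it is a ketal carbon and the only site of C–O heterolysis) and carries the alkyne C2≡C3 that accepts the C10 oxygen.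
4. 8 ⇒ cyclic enol ether 7 (dioxirane; the ring fixes the enol geometry and C8 directs the face) ⇒ lactol 6 ⇒ lactone 4 + enyne 5; 4 ⇒ propanoic acid 1 + (R)-2-vinyloxirane 2.
5. Order of ring formation: temporary tetrahydrofuran (lactone) → oxirane → furanone (temporary ring released) → butenolide/α-methylene lactone → ten-membered ring.

Key step: step 5

Remark (numbering): carbons are named by germacrane numbers: C1 ring ketone, C2=C3 enol ether, ring oxygen between C3 and C10, C4(CH3)=C5, C6 (ester oxygen), C7, C8 (lactone oxygen), C9, C10 (CH3), C11(=C13H2), C12 lactone carbonyl.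
Remark (assumptions): (R)-2-vinyloxirane and (R)-2-methylglycidol are taken as purchasable single enantiomers; epoxide 8 is not purified but concentrated cold and used at once.

**Route**

Step 1
Reactants: 1 propanoic acid; 2 (R)-2-vinyloxirane
Product: 4 (5S)-3-methyl-5-vinyldihydrofuran-2(3H)-one (C3 epimers), via hydroxy acid 3 (not isolated)
Conditions: LDA (2.2 equiv), THF, 0 °C; then 2, 0 °C to rt; 2 M HCl; TsOH (cat.), toluene, 60 °C
Reagents that add atoms: none
Why: Alkylation of the carboxylic acid dianion by SN2 opening of the epoxide at its CH2 terminus leaves the allylic C–O stereocentre (C8, S) untouched, and acid closes the γ-lactone; the C10 epimer mixture does not matter because C10 becomes sp2 in step 3.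

Step 2
Reactants: 4 (5S)-3-methyl-5-vinyldihydrofuran-2(3H)-one; 5 2-methylbut-1-en-3-yne
Product: 6 (5S)-3-methyl-2-(3-methylbut-3-en-1-yn-1-yl)-5-vinyltetrahydrofuran-2-ol (lactol, epimers at C1 and C10, in equilibrium with the open hydroxy ynone)
Conditions: 5, n-BuLi, THF, −78 °C; then 4, −78 °C; AcOH quench
Reagents that add atoms: none
Why: 1,2-Addition of a lithium acetylide to a lactone should stop at the tetrahedral lactolate at −78 °C and give the lactol on work-up; no stereocentre of the target is set here.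

Step 3
Reactants: 6 (5S)-3-methyl-2-(3-methylbut-3-en-1-yn-1-yl)-5-vinyltetrahydrofuran-2-ol
Product: 7 (S)-4-methyl-5-(3-methylbut-3-en-1-yn-1-yl)-2-vinyl-2,3-dihydrofuran
Conditions: PPTS (cat.), 4 Å MS, toluene, 50 °C; Et3N added before concentration
Reagents that add atoms: none
Why: Acid-catalysed cyclodehydration of a lactol through the alkyne-stabilized oxocarbenium ion; the proton can only be lost from C10, which should give the endocyclic tetrasubstituted enol ether whose ring fixes the enol geometry.

Step 4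
Reactants: 7 (S)-4-methyl-5-(3-methylbut-3-en-1-yn-1-yl)-2-vinyl-2,3-dihydrofuran
Product: 8 (1R,3S,5R)-5-methyl-1-(3-methylbut-3-en-1-yn-1-yl)-3-vinyl-2,6-dioxabicyclo[3.1.0]hexane
Conditions: DMDO (1.05 equiv, acetone), CH2Cl2, −78 °C; volatiles removed at −20 °C; used at once
Reagents that add atoms: dimethyldioxirane, CC1(C)OO1
Why: Dioxirane epoxidation is fastest at the electron-rich enol ether, and attack anti to the C8 vinyl group (the same 1,3-anti bias as in alkylations of γ-substituted butyrolactone enolates) should set C10 as R.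

Step 5
Reactants: 8 (1R,3S,5R)-5-methyl-1-(3-methylbut-3-en-1-yn-1-yl)-3-vinyl-2,6-dioxabicyclo[3.1.0]hexane
Product: 10 (R)-2-[(S)-2-hydroxybut-3-en-1-yl]-2-methyl-5-(prop-1-en-2-yl)furan-3(2H)-one, via dihydroxy ynone 9 (not isolated)
Conditions: THF–H2O (10:1), 0 °C; then Et2NH (1.5 equiv), rt
Reagents that add atoms: water, O
Why: Water adds at the ketal carbon C1 as the oxirane C1–O bond ionizes (oxocarbenium stabilized by O8 and the alkyne), the resulting 2-hydroxy lactol opens to hydroxy ynone 9, and the tertiary C10 hydroxyl, which is the former oxirane oxygen, adds to the amine-activated ynone to close the furanone. The closest known reaction types are the hydrolytic (Rubottom-type) opening of enol-ether epoxides to α-hydroxy ketones and the diethylamine-mediated cyclization of α'-hydroxy ynones to 3(2H)-furanones. The ring closes in a formal 5-endo-dig mode (through the β-enaminone, 5-exo-trig addition–elimination); in sum the three oxirane atoms O, C10 and C1 are kept and C2 and C3 are inserted, a 3 → 5 ring expansion. No new stereocentre is formed, and C10 keeps its configuration because its C–O bond is never broken. The step needs heterolysis at C1–O and not at C10–O, which the ketal character of C1 secures, and cyclization by the C10 hydroxyl and not the C8 hydroxyl, which ring size (5 versus 7) secures. The same operation removes the temporary tetrahydrofuran and frees the C8 hydroxyl used in step 6.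

Step 6
Reactants: 10 (R)-2-[(S)-2-hydroxybut-3-en-1-yl]-2-methyl-5-(prop-1-en-2-yl)furan-3(2H)-one; 11 2-(bromomethyl)acrylic acid
Product: 12 (S)-1-[(R)-2-methyl-3-oxo-5-(prop-1-en-2-yl)-2,3-dihydrofuran-2-yl]but-3-en-2-yl 2-(bromomethyl)acrylate
Conditions: DCC, DMAP (5 mol %), CH2Cl2, 0 °C
Reagents that add atoms: none
Why: Steglich esterification of the secondary allylic alcohol proceeds with retention at C8, and low temperature with only catalytic DMAP should limit SN2' attack on the allylic bromide.

Step 7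
Reactants: 12 (S)-1-[(R)-2-methyl-3-oxo-5-(prop-1-en-2-yl)-2,3-dihydrofuran-2-yl]but-3-en-2-yl 2-(bromomethyl)acrylate
Product: 13 (S)-3-(bromomethyl)-5-{[(R)-2-methyl-3-oxo-5-(prop-1-en-2-yl)-2,3-dihydrofuran-2-yl]methyl}furan-2(5H)-one
Conditions: Grubbs II (5 mol %), CH2Cl2 (0.01 M), 40 °C
Reagents that add atoms: none
Why: Ring-closing metathesis of the vinyl group with the acrylate closes the five-membered butenolide; closure onto the isopropenyl group would need a strained bridged seven-membered ring and should not compete.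

Step 8
Reactants: 13 (S)-3-(bromomethyl)-5-{[(R)-2-methyl-3-oxo-5-(prop-1-en-2-yl)-2,3-dihydrofuran-2-yl]methyl}furan-2(5H)-one; 14 acrolein
Product: 15 (4S,5S)-4-[(R)-1-hydroxyprop-2-en-1-yl]-3-methylene-5-{[(R)-2-methyl-3-oxo-5-(prop-1-en-2-yl)-2,3-dihydrofuran-2-yl]methyl}dihydrofuran-2(3H)-one
Conditions: In powder (1.5 equiv), 14 (3 equiv), THF–H2O (1:1), rt
Reagents that add atoms: none
Why: Indium-mediated Barbier allylation at the γ-carbon (C7) through a chair transition state: attack on the ring face anti to the C8 substituent should give the trans lactone, the ring-enforced E geometry of the allyl unit should give anti (crotyl-type) selectivity and set C6 as R, and the allylic transposition creates the exocyclic methylene.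

Step 9
Reactants: 15 (4S,5S)-4-[(R)-1-hydroxyprop-2-en-1-yl]-3-methylene-5-{[(R)-2-methyl-3-oxo-5-(prop-1-en-2-yl)-2,3-dihydrofuran-2-yl]methyl}dihydrofuran-2(3H)-one
Product: 16 (4Z,6R,7S,8S,10R)-6-hydroxy-1-oxo-3,10-epoxygermacra-2,4,11(13)-trien-12,8-olide (des-acyl target)
Conditions: Hoveyda–Grubbs II (15 mol %), 1,4-benzoquinone (10 mol %), toluene (1 mM), 100 °C
Reagents that add atoms: none
Why: Ring-closing metathesis that initiates at the monosubstituted vinyl group and closes onto the isopropenyl group should give the trisubstituted C4=C5 alkene, Z by ring constraint; high dilution disfavours oligomers and benzoquinone suppresses isomerization of the allylic alcohol.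

Step 10
Reactants: 17 (R)-2-methylglycidol
Product: 18 (S)-2-methyloxirane-2-carboxylic acid
Conditions: RuCl3·xH2O (2 mol %), NaIO4 (4 equiv), MeCN–EtOAc–H2O, 0 °C to rt
Reagents that add atoms: sodium periodate, [Na+].[O-][I](=O)(=O)=O (oxygen delivered through RuO4); water, O
Why: Ruthenium tetroxide oxidation of an epoxy alcohol to the epoxy acid does not touch the quaternary stereocentre (the descriptor changes from R to S only through the priority change).

Step 11
Reactants: 16 (4Z,6R,7S,8S,10R)-6-hydroxy-1-oxo-3,10-epoxygermacra-2,4,11(13)-trien-12,8-olide; 18 (S)-2-methyloxirane-2-carboxylic acid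
Product: 19 (4Z,6R,7R,8S,10R)-1-oxo-3,10-epoxy-12,8-olidogermacra-2,4,11(13)-trien-6-yl (2S)-2-methyloxirane-2-carboxylate (target)
Conditions: 18, 2,4,6-trichlorobenzoyl chloride, Et3N, THF, 0 °C; then 16, DMAP, toluene, rt
Reagents that add atoms: none
Why: Yamaguchi esterification through the mixed anhydride should acylate the hindered C6 alcohol with retention at C6, and the mild amine base should leave the glycidate epoxide and the α-methylene lactone intact.

**Compound list**

1 | propanoic acid | CCC(=O)O | starting material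
2 | (R)-2-vinyloxirane | C=C[C@@H]1CO1 | starting material
3 | (4S)-4-hydroxy-2-methylhex-5-enoic acid (C2 epimers) | CC(C[C@H](O)C=C)C(=O)O | intermediate
4 | (5S)-3-methyl-5-vinyldihydrofuran-2(3H)-one (C3 epimers) | CC1C[C@@H](C=C)OC1=O | intermediate
5 | 2-methylbut-1-en-3-yne | C=C(C)C#C | starting material
6 | (5S)-3-methyl-2-(3-methylbut-3-en-1-yn-1-yl)-5-vinyltetrahydrofuran-2-ol (epimers at C2, C3) | CC1C[C@@H](C=C)OC1(O)C#CC(C)=C | intermediate
7 | (S)-4-methyl-5-(3-methylbut-3-en-1-yn-1-yl)-2-vinyl-2,3-dihydrofuran | CC1=C(C#CC(C)=C)O[C@H](C=C)C1 | intermediate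
8 | (1R,3S,5R)-5-methyl-1-(3-methylbut-3-en-1-yn-1-yl)-3-vinyl-2,6-dioxabicyclo[3.1.0]hexane | C=C[C@@H]1C[C@@]2(C)O[C@@]2(C#CC(C)=C)O1 | intermediate
9 | (6R,8S)-6,8-dihydroxy-2,6-dimethyldeca-1,9-dien-3-yn-5-one | C=C[C@@H](O)C[C@@](C)(O)C(=O)C#CC(C)=C | intermediate
10 | (R)-2-[(S)-2-hydroxybut-3-en-1-yl]-2-methyl-5-(prop-1-en-2-yl)furan-3(2H)-one | C=C[C@@H](O)C[C@@]1(C)OC(C(C)=C)=CC1=O | intermediate
11 | 2-(bromomethyl)acrylic acid | C=C(CBr)C(=O)O | starting material
12 | (S)-1-[(R)-2-methyl-3-oxo-5-(prop-1-en-2-yl)-2,3-dihydrofuran-2-yl]but-3-en-2-yl 2-(bromomethyl)acrylate | C=C[C@@H](OC(=O)C(=C)CBr)C[C@@]1(C)OC(C(C)=C)=CC1=O | intermediate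
13 | (S)-3-(bromomethyl)-5-{[(R)-2-methyl-3-oxo-5-(prop-1-en-2-yl)-2,3-dihydrofuran-2-yl]methyl}furan-2(5H)-one | BrCC1=C[C@H](C[C@@]2(C)OC(C(C)=C)=CC2=O)OC1=O | intermediate
14 | acrolein | C=CC=O | starting material
15 | (4S,5S)-4-[(R)-1-hydroxyprop-2-en-1-yl]-3-methylene-5-{[(R)-2-methyl-3-oxo-5-(prop-1-en-2-yl)-2,3-dihydrofuran-2-yl]methyl}dihydrofuran-2(3H)-one | C=C1C(=O)O[C@@H](C[C@@]2(C)OC(C(C)=C)=CC2=O)[C@@H]1[C@H](O)C=C | intermediate
16 | (4Z,6R,7S,8S,10R)-6-hydroxy-1-oxo-3,10-epoxygermacra-2,4,11(13)-trien-12,8-olide | C=C1C(=O)O[C@H]2C[C@@]3(C)OC(=CC3=O)/C(C)=C\[C@@H](O)[C@H]12 | intermediate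
17 | (R)-2-methylglycidol | OC[C@]1(C)CO1 | starting material
18 | (S)-2-methyloxirane-2-carboxylic acid | OC(=O)[C@]1(C)CO1 | intermediate
19 | (4Z,6R,7R,8S,10R)-1-oxo-3,10-epoxy-12,8-olidogermacra-2,4,11(13)-trien-6-yl (2S)-2-methyloxirane-2-carboxylate | C=C1C(=O)O[C@H]2C[C@@]3(C)OC(=CC3=O)/C(C)=C\[C@@H](OC(=O)[C@]3(C)CO3)[C@H]12 | target

**Step count and risks**

Total step count: 11. Longest linear sequence: 10 (steps 1–9 and 11).

Steps most likely to fail:

1. Step 9 (macrocyclic RCM). Closure onto the 1,1-disubstituted, dienone-conjugated isopropenyl group may be slow, so that intermolecular metathesis and catalyst decay outrun formation of the strained ring. The fallback forms the ring at C6–C7 instead, with the Z alkene already in place; it sets out from lactone 4 and comes back at 16. Lactone 4 would be treated with the dilithio derivative of commercial (Z)-3-methylpent-2-en-4-yn-1-ol (n-BuLi, THF, −78 °C) to give lactol F1. Dehydration (PPTS, 4 Å MS) should give enol ether F2, and DMDO at −78 °C epoxy ketal F3. Water and then Et2NH should give, through dihydroxy ynone F4 (not isolated), furanone diol F5. TEMPO/PhI(OAc)2 should oxidize only the primary allylic alcohol to the (Z)-enal F6. Steglich esterification with 11 would give bromomethylacrylate F7, and RCM butenolide enal F8. Indium in THF–H2O at high dilution should then close C6–C7 by intramolecular Barbier allylation to give 16.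

2. Step 4 (epoxidation). Oxygen transfer to the nearly flat dihydrofuran may show poor facial selectivity, because the directing C8 vinyl group is remote, and give a mixture of C10 epimers. The fallback sets out from 4 and comes back at 10. The potassium enolate of 4 (KHMDS, −78 °C) would be hydroxylated with 2-(phenylsulfonyl)-3-phenyloxaziridine trans to the vinyl group to give hydroxy lactone F9. Addition of the lithium acetylide of 5 (2.2 equiv) should give 9, and Et2NH should cyclize it to 10.

3. Step 8 (Barbier allylation). An open transition state may erode the simple diastereoselectivity at C6, and acrolein may polymerize. The fallback sets out from 15 (as the C6 epimer mixture) and comes back at 15. Dess–Martin oxidation would give vinyl ketone F10, and oxazaborolidine-catalysed (CBS) reduction with catecholborane at −78 °C, with the catalyst enantiomer chosen for the (6R)-alcohol, should set C6 by reagent control.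

Further compounds
F1 | step 9 | (5S)-2-[(Z)-5-hydroxy-3-methylpent-3-en-1-yn-1-yl]-3-methyl-5-vinyltetrahydrofuran-2-ol | CC1C[C@@H](C=C)OC1(O)C#C/C(C)=C\CO
F2 | step 9 | (S,Z)-3-methyl-5-(3-methyl-5-vinyl-4,5-dihydrofuran-2-yl)pent-2-en-4-yn-1-ol | CC1=C(C#C/C(C)=C\CO)O[C@H](C=C)C1
F3 | step 9 | (Z)-3-methyl-5-[(1R,3S,5R)-5-methyl-3-vinyl-2,6-dioxabicyclo[3.1.0]hexan-1-yl]pent-2-en-4-yn-1-ol | C=C[C@@H]1C[C@@]2(C)O[C@@]2(C#C/C(C)=C\CO)O1
F4 | step 9 | (2Z,7R,9S)-1,7,9-trihydroxy-3,7-dimethylundeca-2,10-dien-4-yn-6-one | C=C[C@@H](O)C[C@@](C)(O)C(=O)C#C/C(C)=C\CO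
F5 | step 9 | (R)-2-[(S)-2-hydroxybut-3-en-1-yl]-5-[(Z)-4-hydroxybut-2-en-2-yl]-2-methylfuran-3(2H)-one | C=C[C@@H](O)C[C@@]1(C)OC(/C(C)=C\CO)=CC1=O
F6 | step 9 | (Z)-3-{(R)-5-[(S)-2-hydroxybut-3-en-1-yl]-5-methyl-4-oxo-4,5-dihydrofuran-2-yl}but-2-enal | C=C[C@@H](O)C[C@@]1(C)OC(/C(C)=C\C=O)=CC1=O
F7 | step 9 | (S)-1-{(R)-2-methyl-3-oxo-5-[(Z)-4-oxobut-2-en-2-yl]-2,3-dihydrofuran-2-yl}but-3-en-2-yl 2-(bromomethyl)acrylate | C=C[C@@H](OC(=O)C(=C)CBr)C[C@@]1(C)OC(/C(C)=C\C=O)=CC1=O
F8 | step 9 | (Z)-3-{(R)-5-{[(S)-4-(bromomethyl)-5-oxo-2,5-dihydrofuran-2-yl]methyl}-5-methyl-4-oxo-4,5-dihydrofuran-2-yl}but-2-enal | BrCC1=C[C@H](C[C@@]2(C)OC(/C(C)=C\C=O)=CC2=O)OC1=O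
F9 | step 4 | (3R,5S)-3-hydroxy-3-methyl-5-vinyldihydrofuran-2(3H)-one | C[C@@]1(O)C[C@@H](C=C)OC1=O
F10 | step 8 | (4R,5S)-4-acryloyl-3-methylene-5-{[(R)-2-methyl-3-oxo-5-(prop-1-en-2-yl)-2,3-dihydrofuran-2-yl]methyl}dihydrofuran-2(3H)-one | C=C1C(=O)O[C@@H](C[C@@]2(C)OC(C(C)=C)=CC2=O)[C@@H]1C(=O)C=C
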